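**Convention:** C1–C15 are germacrane positions of the target (C6 carries the lactone oxygen, C12 is the lactone carbonyl, C13 the CH2Cl carbon, C14 and C15 the methyls on C10 and C4). The target is (2S,6R,7R,8R,11S) with 1(10)Z and 4Z double bonds.

**Assumption:** the ligand and catalyst enantiomers named in steps 3 and 6 and in the fallbacks are taken to give the configurations stated; if the sense proves opposite, the antipode is used.

## Retrosynthetic overview

1. The chlorohydrin comes from the 11,13-spiro-epoxide (chloride opening at C13), and the epoxide from the α-methylene lactone by nucleophilic epoxidation.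
2. The ten-membered ring is closed last at C7–C8 by a 10-exo addition of a samarium ketyl radical (C8 aldehyde) to C7 of a preformed 3-(acetoxymethyl)butenolide. This sets C7 and C8 and releases the exocyclic methylene in the same operation.
3. The butenolide comes from a chromium/nickel coupling at C6–C7 of a Z-enal (held as its lactol) with a Z-β-iodo-α-(hydroxymethyl)acrylate; this sets C6.
4. The C2–C3 bond, C2 and the Z-C4=C5 bond come from an asymmetric vinylogous aldol/lactonisation of a Z-enynal with a senecioate dienolate. The Z-C1=C10 bond is bought in, and the terminal alkyne is the masked C8 aldehyde.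
5. Ring order: temporary six-membered lactone, then butenolide, then ten-membered carbocycle, then epoxide opened to the chlorohydrin.

## Route

Step 1
Reactants: 1 (2Z)-3-methylpent-2-en-4-yn-1-ol
Product: 2 (2Z)-3-methylpent-2-en-4-ynal
Conditions: MnO2 (10 equiv), CH2Cl2, 20 °C
Reagents that add atoms: none
Why: Allylic alcohol oxidation with activated MnO2 is mild enough to keep the Z-enyne geometry and stops at the aldehyde; no stereocentre is formed.

Step 2
Reactants: 3 methyl 3-methylbut-2-enoate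
Product: 4 1-methoxy-3-methyl-1-(trimethylsilyloxy)buta-1,3-diene
Conditions: LiN(i-Pr)2, THF, −78 °C; then Me3SiCl
Reagents that add atoms: chlorotrimethylsilane C[Si](C)(C)Cl
Why: Kinetic γ-deprotonation of the senecioate and O-silylation give the vinylketene silyl acetal (silyl dienolate formation); no stereocentre is formed.

Step 3
Reactants: 2 (2Z)-3-methylpent-2-en-4-ynal; 4 1-methoxy-3-methyl-1-(trimethylsilyloxy)buta-1,3-diene
Product: 6 (6S)-4-methyl-6-[(1Z)-2-methylbut-1-en-3-yn-1-yl]-5,6-dihydro-2H-pyran-2-one, via aldolate 5 (not isolated)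
Conditions: Cu(OTf)2 (10 mol %), (S)-Tol-BINAP (11 mol %), (Bu4N)(Ph3SiF2) (20 mol %), THF, −78 to 20 °C
Reagents that add atoms: none
Why: Catalytic asymmetric vinylogous Mukaiyama aldol reaction in which the Tol-BINAP-bound copper dienolate from 4 attacks one face of the enal through its γ-carbon to set C2 as S, and the Z-aldolate closes onto the ester so that the new C4=C5 bond is fixed Z inside the six-membered lactone.

Step 4
Reactants: 6 (6S)-4-methyl-6-[(1Z)-2-methylbut-1-en-3-yn-1-yl]-5,6-dihydro-2H-pyran-2-one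
Product: 7 (6S)-4-methyl-6-[(1Z)-2-methylbut-1-en-3-yn-1-yl]-5,6-dihydro-2H-pyran-2-ol (anomer mixture; cyclic form of the Z-enal with C6 as the aldehyde carbon)
Conditions: i-Bu2AlH (1.1 equiv), CH2Cl2, −78 °C; aqueous potassium sodium tartrate
Reagents that add atoms: none
Why: Half-reduction of the lactone to the lactol by 1,2-hydride delivery at low temperature leaves C2 and both alkenes untouched.

Step 5
Reactants: 8 methyl prop-2-ynoate; 9 formaldehyde (monomer from cracked paraformaldehyde)
Product: 10 methyl (2Z)-2-(hydroxymethyl)-3-iodoprop-2-enoate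
Conditions: MgI2 (1.2 equiv), CH2Cl2, 0 °C
Reagents that add atoms: magnesium diiodide [Mg+2].[I-].[I-]
Why: Iodide-triggered Morita–Baylis–Hillman-type aldol (β-iodo variant) in which iodide adds to the propiolate and the resulting allenolate captures formaldehyde, giving under kinetic control the Z-alkene with iodine cis to the ester; no stereocentre is formed.

Step 6
Reactants: 7 (6S)-4-methyl-6-[(1Z)-2-methylbut-1-en-3-yn-1-yl]-5,6-dihydro-2H-pyran-2-ol; 10 methyl (2Z)-2-(hydroxymethyl)-3-iodoprop-2-enoate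
Product: 12 (5R)-5-[(1Z,4S,5Z)-4-hydroxy-2,6-dimethylocta-1,5-dien-7-yn-1-yl]-3-(hydroxymethyl)furan-2(5H)-one, via hydroxy ester 11 (not isolated)
Conditions: CrCl2 (4 equiv), (S)-N-[2-(4-isopropyl-4,5-dihydro-1,3-oxazol-2-yl)-6-methylphenyl]methanesulfonamide (4.4 equiv), Et3N, NiCl2(2,9-dimethyl-1,10-phenanthroline) (5 mol %), THF/MeCN, 20 °C
Reagents that add atoms: none
Why: Nozaki–Hiyama–Kishi coupling in which the alkenylchromium formed from 10 with retention of geometry adds to the ring-opened Z-enal form of 7 under control of the chiral sulfonamide on chromium to set C6 as R, after which the alkoxide closes onto the cis ester to give the butenolide.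

Step 7
Reactants: 12 (5R)-5-[(1Z,4S,5Z)-4-hydroxy-2,6-dimethylocta-1,5-dien-7-yn-1-yl]-3-(hydroxymethyl)furan-2(5H)-one
Product: 13 [(5R)-5-[(1Z,4S,5Z)-4-acetoxy-2,6-dimethylocta-1,5-dien-7-yn-1-yl]-2-oxo-2,5-dihydrofuran-3-yl]methyl acetate
Conditions: Ac2O, pyridine, CH2Cl2, 0 °C
Reagents that add atoms: acetic anhydride CC(=O)OC(C)=O
Why: Plain O-acylation installs the C2 acetate of the target and turns the C13 oxygen into a leaving group, with pyridine too weak a base to epimerise C6; no stereocentre is changed.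

Step 8
Reactants: 13 [(5R)-5-[(1Z,4S,5Z)-4-acetoxy-2,6-dimethylocta-1,5-dien-7-yn-1-yl]-2-oxo-2,5-dihydrofuran-3-yl]methyl acetate
Product: 14 [(5R)-5-[(1Z,4S,5Z)-4-acetoxy-2,6-dimethyl-8-oxoocta-1,5-dien-1-yl]-2-oxo-2,5-dihydrofuran-3-yl]methyl acetate
Conditions: [CpRu(MeCN)(L)2]PF6 (L = 6-tert-butyl-2-(diphenylphosphino)pyridine, 5 mol %), H2O (5 equiv), acetone, 50 °C
Reagents that add atoms: water O
Why: Anti-Markovnikov alkyne hydration through a ruthenium vinylidene gives the β,γ-unsaturated aldehyde under neutral conditions, so the Z-C1=C10 bond neither isomerises nor moves into conjugation; no stereocentre is formed.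

Step 9
Reactants: 14 [(5R)-5-[(1Z,4S,5Z)-4-acetoxy-2,6-dimethyl-8-oxoocta-1,5-dien-1-yl]-2-oxo-2,5-dihydrofuran-3-yl]methyl acetate
Product: 16 (2S,6R,7R,8R)-2,8-diacetoxy-(1(10)Z,4Z)-germacra-1(10),4,11(13)-trien-12,6-olide, via diiodosamarium alkoxide 15 (not isolated)
Conditions: SmI2 (3 equiv), THF, −78 to 0 °C, syringe-pump addition of 14 (final 2 mM); then Ac2O, 4-(dimethylamino)pyridine, 0 °C
Reagents that add atoms: acetic anhydride CC(=O)OC(C)=O
Why: Proposed new method: SmI2 reduces the aldehyde to a ketyl radical that adds 10-exo to C7 of the butenolide (a polarity-matched ketyl–olefin addition whose closest precedents are intermolecular SmI2 ketyl–butenolide couplings and eight-membered SmI2 ketyl–olefin cyclisations), attacking the face anti to the C6 substituent (7R, trans-fused lactone) with the O–Sm group anti to the lactone α-carbon and H8 in the most crowded position (8R), after which the α-ester radical is reduced to a samarium enolate that expels the C13 acetate to give the exocyclic methylene and the C8 alkoxide is acetylated in the flask.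

Step 10
Reactants: 16 (2S,6R,7R,8R)-2,8-diacetoxy-(1(10)Z,4Z)-germacra-1(10),4,11(13)-trien-12,6-olide
Product: 18 (2S,6R,7R,8R,11S)-2,8-diacetoxy-13-chloro-11-hydroxy-(1(10)Z,4Z)-germacra-1(10),4-dien-12,6-olide (CNP0182971.4), via spiro epoxide 17 (not isolated)
Conditions: t-BuOOH (1.5 equiv), n-BuLi (1.2 equiv), THF, −20 °C; then AcOH, LiCl, 20 °C
Reagents that add atoms: tert-butyl hydroperoxide CC(C)(C)OO; lithium chloride [Li+].[Cl-]
Why: Nucleophilic (Weitz–Scheffer-type) epoxidation in which t-BuOOLi adds only to the electron-poor exocyclic alkene and the enolate closes on the face anti to the C8-bearing branch at C7 (11R epoxide), followed by SN2 opening by chloride at the primary C13 with retention at C11, which becomes 11S by priority change only.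

## Compound list

1 | (2Z)-3-methylpent-2-en-4-yn-1-ol | OC/C=C(/C)C#C | starting material
2 | (2Z)-3-methylpent-2-en-4-ynal | O=C/C=C(/C)C#C | intermediate
3 | methyl 3-methylbut-2-enoate | COC(=O)C=C(C)C | starting material
4 | 1-methoxy-3-methyl-1-(trimethylsilyloxy)buta-1,3-diene (ketene acetal geometry not controlled, used as formed) | COC(O[Si](C)(C)C)=CC(C)=C | intermediate
5 | monovalent copper alkoxide of methyl (2Z,5S,6Z)-5-hydroxy-3,7-dimethylnona-2,6-dien-8-ynoate (Tol-BINAP on copper not drawn) | COC(=O)/C=C(/C)C[C@H](O[Cu])/C=C(/C)C#C | intermediate (not isolated)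
6 | (6S)-4-methyl-6-[(1Z)-2-methylbut-1-en-3-yn-1-yl]-5,6-dihydro-2H-pyran-2-one | O=C1C=C(C)C[C@H](O1)/C=C(/C)C#C | intermediate
7 | (6S)-4-methyl-6-[(1Z)-2-methylbut-1-en-3-yn-1-yl]-5,6-dihydro-2H-pyran-2-ol (anomer mixture) | OC1C=C(C)C[C@H](O1)/C=C(/C)C#C | intermediate
8 | methyl prop-2-ynoate | COC(=O)C#C | starting material
9 | formaldehyde | C=O | starting material
10 | methyl (2Z)-2-(hydroxymethyl)-3-iodoprop-2-enoate | COC(=O)/C(CO)=C\I | intermediate
11 | methyl (2Z,4R,5Z,8S,9Z)-4,8-dihydroxy-2-(hydroxymethyl)-6,10-dimethyldodeca-2,5,9-trien-11-ynoate | COC(=O)/C(CO)=C\[C@H](O)/C=C(/C)C[C@H](O)/C=C(/C)C#C | intermediate (not isolated)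
12 | (5R)-5-[(1Z,4S,5Z)-4-hydroxy-2,6-dimethylocta-1,5-dien-7-yn-1-yl]-3-(hydroxymethyl)furan-2(5H)-one | O=C1O[C@H](/C=C(/C)C[C@H](O)/C=C(/C)C#C)C=C1CO | intermediate
13 | [(5R)-5-[(1Z,4S,5Z)-4-acetoxy-2,6-dimethylocta-1,5-dien-7-yn-1-yl]-2-oxo-2,5-dihydrofuran-3-yl]methyl acetate | O=C1O[C@H](/C=C(/C)C[C@H](OC(C)=O)/C=C(/C)C#C)C=C1COC(C)=O | intermediate
14 | [(5R)-5-[(1Z,4S,5Z)-4-acetoxy-2,6-dimethyl-8-oxoocta-1,5-dien-1-yl]-2-oxo-2,5-dihydrofuran-3-yl]methyl acetate | O=C1O[C@H](/C=C(/C)C[C@H](OC(C)=O)/C=C(/C)CC=O)C=C1COC(C)=O | intermediate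
15 | O-diiodosamarium alkoxide (trivalent samarium) of (2S,6R,7R,8R)-2-acetoxy-8-hydroxy-(1(10)Z,4Z)-germacra-1(10),4,11(13)-trien-12,6-olide | CC(=O)O[C@@H]1/C=C(/C)C[C@@H](O[Sm](I)I)[C@@H]2[C@@H](/C=C(/C)C1)OC(=O)C2=C | intermediate (not isolated)
16 | (2S,6R,7R,8R)-2,8-diacetoxy-(1(10)Z,4Z)-germacra-1(10),4,11(13)-trien-12,6-olide | CC(=O)O[C@@H]1/C=C(/C)C[C@@H](OC(C)=O)[C@@H]2[C@@H](/C=C(/C)C1)OC(=O)C2=C | intermediate
17 | (2S,6R,7R,8R,11R)-2,8-diacetoxy-11,13-epoxy-(1(10)Z,4Z)-germacra-1(10),4-dien-12,6-olide | CC(=O)O[C@@H]1/C=C(/C)C[C@@H](OC(C)=O)[C@@H]2[C@@H](/C=C(/C)C1)OC(=O)[C@]23CO3 | intermediate (not isolated)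
18 | (2S,6R,7R,8R,11S)-2,8-diacetoxy-13-chloro-11-hydroxy-(1(10)Z,4Z)-germacra-1(10),4-dien-12,6-olide, i.e. (3S,3aR,4R,6Z,8S,10Z,11aR)-3-(chloromethyl)-3-hydroxy-6,10-dimethyl-2-oxo-2,3,3a,4,5,8,9,11a-octahydrocyclodeca[b]furan-4,8-diyl diacetate | CC(=O)O[C@@H]1/C=C(/C)C[C@@H](OC(C)=O)[C@@H]2[C@@H](/C=C(/C)C1)OC(=O)[C@]2(O)CCl | target

## Step count and risks

Total step count: 10 (steps 2 and 5 are side branches).
Longest linear sequence: 8 steps (1 → 2 → 6 → 7 → 12 → 13 → 14 → 16 → 18; steps 1, 3, 4, 6, 7, 8, 9, 10).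

**Step 9 (ketyl radical macrocyclisation)** is the step most likely to fail. The ketyl may be reduced or dimerise before a ten-membered ring closes, SmI2 may transfer an electron to the butenolide instead, the ring fusion or C8 may come out wrong, and the C8 alkoxide may translactonise before it is acetylated. The fallback sets out from 14 and returns at 16. Acetyl bromide with catalytic ZnCl2 adds across the aldehyde to give the bromo acetate F9 (both C8 epimers). Slow addition of Bu3SnH and azobisisobutyronitrile in refluxing benzene at high dilution then generates a neutral α-acetoxyalkyl radical that makes the same C7–C8 bond but ends by hydrogen-atom transfer, giving the macrocyclic triacetate F10 with the C8 acetate already in place. DBU then eliminates the C13 acetate to give 16. This replaces electron-transfer chemistry by a tin hydride chain, so the butenolide and the alkoxide problems disappear.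

**Step 6 (chromium/nickel coupling on the lactol)** is second. The lactol may open too slowly, and catalyst control at C6 with a β-iodoacrylate partner may be modest. The fallback sets out from 6 and returns at 12.
- The lithium acetylide of tert-butyldimethyl(prop-2-yn-1-yloxy)silane opens the lactone to the hydroxy ynone F4, and TBSCl/imidazole gives the bis-silyl ynone F5.
- Transfer hydrogenation with RuCl(p-cymene)[(R,R)-TsDPEN] in i-PrOH sets C6 in the propargylic alcohol F6.
- Hydroxyl-directed trans-hydroalumination with NaAlH2(OCH2CH2OMe)2 followed by I2 gives the Z-vinyl iodide F7.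
- Carbonylative lactonisation (Pd(PPh3)4, CO, Et3N) gives the silylated butenolide F8, and HF·pyridine removes both silyl groups to give 12.

Here C6 is set by a ketone reduction of known sense instead of by a carbonyl addition.

**Step 3 (copper-catalysed vinylogous aldol)** is third. The terminal alkyne can be cuprated and stop turnover, and the enantioselectivity of this lactone-forming variant is only moderate to good. The fallback sets out from 2 and returns at 6. A SiCl4/chiral bisphosphoramide-catalysed Mukaiyama aldol of 2 with 2-(trimethylsilyloxy)propene gives the hydroxy ketone F1. Bromoacetyl bromide/pyridine gives the bromoacetate F2, and P(OEt)3 (Arbuzov) gives the phosphonate F3. An intramolecular Horner–Wadsworth–Emmons reaction (LiCl, DBU, MeCN) then closes the lactone 6, the ring again enforcing the Z-C4=C5 bond. No copper is involved and C2 is set in a simple aldehyde aldol.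

Further compounds
F1 | step 3 | (4S,5Z)-4-hydroxy-6-methyloct-5-en-7-yn-2-one | CC(=O)C[C@H](O)/C=C(/C)C#C
F2 | step 3 | (4S,5Z)-6-methyl-2-oxooct-5-en-7-yn-4-yl bromoacetate | CC(=O)C[C@H](OC(=O)CBr)/C=C(/C)C#C
F3 | step 3 | (4S,5Z)-6-methyl-2-oxooct-5-en-7-yn-4-yl (diethoxyphosphoryl)acetate | CC(=O)C[C@H](OC(=O)CP(=O)(OCC)OCC)/C=C(/C)C#C
F4 | step 6 | (5Z,8S,9Z)-1-[(tert-butyldimethylsilyl)oxy]-8-hydroxy-6,10-dimethyldodeca-5,9-diene-2,11-diyn-4-one | CC(C)(C)[Si](C)(C)OCC#CC(=O)/C=C(/C)C[C@H](O)/C=C(/C)C#C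
F5 | step 6 | (5Z,8S,9Z)-1,8-bis[(tert-butyldimethylsilyl)oxy]-6,10-dimethyldodeca-5,9-diene-2,11-diyn-4-one | CC(C)(C)[Si](C)(C)OCC#CC(=O)/C=C(/C)C[C@H](O[Si](C)(C)C(C)(C)C)/C=C(/C)C#C
F6 | step 6 | (4R,5Z,8S,9Z)-1,8-bis[(tert-butyldimethylsilyl)oxy]-6,10-dimethyldodeca-5,9-diene-2,11-diyn-4-ol | CC(C)(C)[Si](C)(C)OCC#C[C@H](O)/C=C(/C)C[C@H](O[Si](C)(C)C(C)(C)C)/C=C(/C)C#C
F7 | step 6 | (2Z,4R,5Z,8S,9Z)-1,8-bis[(tert-butyldimethylsilyl)oxy]-2-iodo-6,10-dimethyldodeca-2,5,9-trien-11-yn-4-ol | CC(C)(C)[Si](C)(C)OC/C(I)=C/[C@H](O)/C=C(/C)C[C@H](O[Si](C)(C)C(C)(C)C)/C=C(/C)C#C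
F8 | step 6 | (5R)-3-{[(tert-butyldimethylsilyl)oxy]methyl}-5-[(1Z,4S,5Z)-4-[(tert-butyldimethylsilyl)oxy]-2,6-dimethylocta-1,5-dien-7-yn-1-yl]furan-2(5H)-one | O=C1O[C@H](/C=C(/C)C[C@H](O[Si](C)(C)C(C)(C)C)/C=C(/C)C#C)C=C1CO[Si](C)(C)C(C)(C)C
F9 | step 9 | [(5R)-5-[(1Z,4S,5Z)-4,8-diacetoxy-8-bromo-2,6-dimethylocta-1,5-dien-1-yl]-2-oxo-2,5-dihydrofuran-3-yl]methyl acetate (both C8 epimers) | O=C1O[C@H](/C=C(/C)C[C@H](OC(C)=O)/C=C(/C)CC(Br)OC(C)=O)C=C1COC(C)=O
F10 | step 9 | (2S,6R,7R,8R)-2,8,13-triacetoxy-(1(10)Z,4Z)-germacra-1(10),4-dien-12,6-olide (C11 epimers) | CC(=O)O[C@@H]1/C=C(/C)C[C@@H](OC(C)=O)[C@@H]2[C@@H](/C=C(/C)C1)OC(=O)C2COC(C)=O
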